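**Retrosynthetic overview**

1. Numbering: C1 lactone C=O, C2 CH2, C3 CH–OO, C4 C(CH3)–O(lactone), C5 ring CH2, C6 C(CH3)(OO)–chain, C7 first chain carbon; the target is (3R,4R,6S). The strategy rests on C6 of the 1,2-dioxane ring: it bears a peroxide oxygen, so it is a latent ring peroxycarbenium carbon, and it lies 1,3 to the quaternary lactone carbon C4 of the cis-fused 1,2-dioxane/γ-lactone, whose lactone oxygen can sit axial and steer a nucleophile.
2. Chain: C8–C9 by cross metathesis of a 6-allyl bicycle with 11-phenylundec-1-ene, then diimide; C6–C7 by allylsilane attack on the peroxycarbenium ion from a 6-methoxy peroxyketal, so the quaternary peroxy carbon is made by C–C and not by C–O bond formation.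
3. Core: O–C3 by peroxy-Michael closure of a methanol-trapped ketone oxide (ozonolysis of a 5-methallyl butenolide); C2=C3 and the lactone C–O by Z-selective olefination and lactonisation; C4–C5 by a catalytic enantioselective carbonyl-ene reaction of methyl pyruvate with isobutene.
4. Ring order: γ-lactone first (as the butenolide), 1,2-dioxane second, side chain last in two stages; the one catalytic stereocentre C4 relays to C3 (ring fusion) and then to C6 (axial attack).

Key step: step 8

Assumption: the (R,R)-tert-butyl-bis(oxazoline) ligand is taken to be the enantiomer that gives the (R) alcohol 3; the sense is to be confirmed on 3 before going on, and the (S,S)-ligand would be used if it proved opposite.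

**Route**

Step 1
Reactants: 1 methyl pyruvate; 2 isobutene
Product: 3 methyl (R)-2-hydroxy-2,4-dimethylpent-4-enoate
Conditions: [Cu((R,R)-t-Bu-box)](SbF6)2 (10 mol %, from CuCl2, the bis(oxazoline) and AgSbF6), isobutene (excess), CH2Cl2, sealed tube, 0 °C to rt
Reagents that add atoms: none
Why: Catalytic enantioselective carbonyl-ene reaction in which the pyruvate chelates the cationic divalent copper centre through both carbonyl oxygens in a square-planar complex whose tert-butyl groups leave one face of the ketone open to isobutene, so the catalyst alone sets C4.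

Step 2
Reactants: 3 methyl (R)-2-hydroxy-2,4-dimethylpent-4-enoate
Product: 4 methyl (R)-2,4-dimethyl-2-(triethylsilyloxy)pent-4-enoate
Conditions: Et3SiOTf, 2,6-lutidine, CH2Cl2, −78 to 0 °C
Reagents that add atoms: triethylsilyl trifluoromethanesulfonate, CC[Si](CC)(CC)OS(=O)(=O)C(F)(F)F
Why: Silylation of a hindered tertiary alcohol with a silyl triflate and a hindered pyridine base, giving an ether that is small enough to go on and come off a tertiary centre and that keeps the oxygen out of the reduction and olefination.

Step 3
Reactants: 4 methyl (R)-2,4-dimethyl-2-(triethylsilyloxy)pent-4-enoate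
Product: 5 (R)-2,4-dimethyl-2-(triethylsilyloxy)pent-4-enal
Conditions: i-Bu2AlH (1.1 equiv), CH2Cl2, −78 °C; MeOH, then aq. KNaC4H4O6
Reagents that add atoms: none
Why: Partial reduction of an ester with i-Bu2AlH at low temperature, where the α-silyloxy group stabilises the tetrahedral aluminium hemiacetal until work-up and the quaternary α-carbon cannot epimerise.

Step 4
Reactants: 5 (R)-2,4-dimethyl-2-(triethylsilyloxy)pent-4-enal; 6 methyl bis(2,2,2-trifluoroethyl)phosphonoacetate
Product: 7 methyl (2Z,4R)-4,6-dimethyl-4-(triethylsilyloxy)hepta-2,6-dienoate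
Conditions: 6, KN(SiMe3)2, 18-crown-6, THF, −78 °C; then 5, −78 °C
Reagents that add atoms: none
Why: Still–Gennari olefination, in which the electron-poor phosphonate anion with a dissociated potassium counter-ion collapses fast and irreversibly through the syn oxaphosphetane to the Z enoate needed for lactonisation, the aldehyde having no α-hydrogen to enolise.

Step 5
Reactants: 7 methyl (2Z,4R)-4,6-dimethyl-4-(triethylsilyloxy)hepta-2,6-dienoate
Product: 9 (R)-5-methyl-5-(2-methylprop-2-en-1-yl)furan-2(5H)-one, via Z-hydroxy enoate 8 (not isolated)
Conditions: HF·pyridine, pyridine, THF, 0 °C to rt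
Reagents that add atoms: none
Why: Buffered fluoride desilylation, after which the tertiary alcohol and the cis-disposed ester should close the butenolide by intramolecular transesterification (5-exo-trig acyl substitution) without touching C4.

Step 6
Reactants: 9 (R)-5-methyl-5-(2-methylprop-2-en-1-yl)furan-2(5H)-one
Product: 12 (5R)-5-(2-hydroperoxy-2-methoxypropyl)-5-methylfuran-2(5H)-one (both ketal epimers), via primary ozonide 10 (not isolated), via carbonyl oxide 11 (not isolated)
Conditions: O3, CH2Cl2/MeOH (4:1), NaHCO3, Sudan Red 7B indicator, −78 °C; N2 purge, no reductant, concentrate cold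
Reagents that add atoms: ozone, [O-][O+]=O; methanol, CO
Why: Ozonolysis with solvent participation, in which ozone adds to the electron-rich 1,1-disubstituted alkene far faster than to the conjugated butenolide alkene, the primary ozonide cleaves to formaldehyde and the more substituted ketone oxide, and methanol traps the latter as the α-methoxy hydroperoxide, the dye end point guarding against overoxidation and the unselective ketal centre being of no consequence.

Step 7
Reactants: 12 (5R)-5-(2-hydroperoxy-2-methoxypropyl)-5-methylfuran-2(5H)-one
Product: 13 (4aR,7aR)-3-methoxy-3,4a-dimethyltetrahydrofuro[3,2-c][1,2]dioxin-6(3H)-one (cis-fused 6-methoxy peroxyketal lactone; both C6 epimers)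
Conditions: Et2NH (0.2 equiv), CF3CH2OH, rt
Reagents that add atoms: none
Why: Amine-catalysed intramolecular peroxy-Michael addition (6-exo-trig) to the β-carbon C3 of the butenolide in a hydrogen-bond-donating solvent, in which the hydroperoxide is tethered to C4 through C5 and C6 and can reach C3 only on its own face, so that C4 sets C3 with a cis ring fusion, while C6 stays a ketal and never becomes a ketone that could expel the lactone carboxylate by β-elimination.

Step 8
Reactants: 13 (4aR,7aR)-3-methoxy-3,4a-dimethyltetrahydrofuro[3,2-c][1,2]dioxin-6(3H)-one; 14 allyltrimethylsilane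
Product: 16 (3S,4aR,7aR)-3-allyl-3,4a-dimethyltetrahydrofuro[3,2-c][1,2]dioxin-6(3H)-one (6-allyl bicycle; 3R,4R,6S in the numbering of the overview), via ring peroxycarbenium ion 15 (not isolated)
Conditions: 14 (3 equiv), SnCl4 (2.2 equiv), CH2Cl2, −78 °C; aq. NaHCO3
Reagents that add atoms: none
Why: SnCl4 ionises the C6–OMe bond (not the O–O bond) of either ketal epimer to the same tertiary ring peroxycarbenium ion 15, which allyltrimethylsilane captures at C6 in an SE2' process with loss of the silyl group, so that the C6–C7 bond and the quaternary peroxy stereocentre form together. The closest known reaction type is the Lewis-acid-mediated Hosomi–Sakurai allylation of ketone-derived monoperoxyketals, 3-alkoxy-1,2-dioxolanes and 3-alkoxy-1,2-dioxanes. No ring closes here, since the lactone (5-exo-trig acyl substitution, step 5) and the dioxane (6-exo-trig peroxy-Michael addition, step 7) are already in place. C6 is the only new stereocentre and is controlled by the ring: the cation should prefer the half-chair with the C4 lactone oxygen pseudoaxial (electrostatically favoured near the positive charge) and the C4 methyl and the C3–C2 bond pseudoequatorial, and stereoelectronically preferred axial attack leading straight to a chair then comes from the face of that oxygen, which places the allyl group cis to the lactone oxygen and the two methyls cis to each other. The selectivity the step needs is facial selectivity at C6, and the substrate secures it because on this path the silane passes only the small axial oxygen, whereas attack through the other half-chair would meet the axial C4 methyl in a syn-diaxial clash. This sense is argued by analogy with six-membered oxocarbenium ions carrying a 1,3-related oxygen substituent and is untested on this bicyclic lactone, and more than two equivalents of SnCl4 are used because the lactone carbonyl binds the first.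

Step 9
Reactants: 17 11-bromoundec-1-ene; 18 phenylmagnesium bromide
Product: 19 11-phenylundec-1-ene
Conditions: Li2CuCl4 (3 mol %), THF, −10 °C to rt
Reagents that add atoms: none
Why: Copper-catalysed Kochi-type cross-coupling of an aryl Grignard reagent with a primary alkyl bromide, to which the remote terminal alkene is inert.

Step 10
Reactants: 16 (3S,4aR,7aR)-3-allyl-3,4a-dimethyltetrahydrofuro[3,2-c][1,2]dioxin-6(3H)-one; 19 11-phenylundec-1-ene
Product: 20 8,9-didehydroplakortolide K (E/Z mixture; E drawn)
Conditions: 19 (4 equiv), second-generation Grubbs catalyst (H2IMes)(PCy3)Cl2Ru=CHPh (5 mol %), 1,4-benzoquinone (10 mol %), CH2Cl2, 40 °C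
Reagents that add atoms: none
Why: Olefin cross metathesis between two unhindered terminal alkenes, driven by loss of ethylene and biased to the cross product by the excess of the cheap partner, with a ruthenium carbene that tolerates dialkyl peroxides, lactones and arenes, the alkene geometry being irrelevant because the alkene is reduced next.

Step 11
Reactants: 20 8,9-didehydroplakortolide K
Product: 21 plakortolide K
Conditions: 2-nitrobenzenesulfonylhydrazide (excess), Et3N, CH2Cl2, rt
Reagents that add atoms: none
Why: Diimide reduction, in which diimide generated in the flask from the sulfonylhydrazide delivers two hydrogens to the disubstituted alkene in a concerted syn transfer and, unlike catalytic hydrogenation, should leave the O–O bond, the lactone and the arene untouched.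

**Compound list**

1 | methyl pyruvate | CC(=O)C(=O)OC | starting material
2 | isobutene (2-methylpropene) | CC(C)=C | starting material
3 | methyl (R)-2-hydroxy-2,4-dimethylpent-4-enoate | COC(=O)[C@](C)(O)CC(C)=C | intermediate
4 | methyl (R)-2,4-dimethyl-2-(triethylsilyloxy)pent-4-enoate | COC(=O)[C@](C)(O[Si](CC)(CC)CC)CC(C)=C | intermediate
5 | (R)-2,4-dimethyl-2-(triethylsilyloxy)pent-4-enal | O=C[C@](C)(O[Si](CC)(CC)CC)CC(C)=C | intermediate
6 | methyl bis(2,2,2-trifluoroethyl)phosphonoacetate | COC(=O)CP(=O)(OCC(F)(F)F)OCC(F)(F)F | starting material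
7 | methyl (2Z,4R)-4,6-dimethyl-4-(triethylsilyloxy)hepta-2,6-dienoate | COC(=O)/C=C\[C@](C)(O[Si](CC)(CC)CC)CC(C)=C | intermediate
8 | methyl (2Z,4R)-4-hydroxy-4,6-dimethylhepta-2,6-dienoate (Z-hydroxy enoate; not isolated) | COC(=O)/C=C\[C@](C)(O)CC(C)=C | intermediate
9 | (R)-5-methyl-5-(2-methylprop-2-en-1-yl)furan-2(5H)-one | O=C1C=C[C@@](C)(CC(C)=C)O1 | intermediate
10 | (5R)-5-methyl-5-[(4-methyl-1,2,3-trioxolan-4-yl)methyl]furan-2(5H)-one (primary ozonide; not isolated) | O=C1C=C[C@@](C)(CC2(C)COOO2)O1 | intermediate
11 | carbonyl oxide (ketone oxide) of (R)-5-methyl-5-(2-oxopropyl)furan-2(5H)-one (not isolated) | O=C1C=C[C@@](C)(CC(C)=[O+][O-])O1 | intermediate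
12 | (5R)-5-(2-hydroperoxy-2-methoxypropyl)-5-methylfuran-2(5H)-one (both ketal epimers) | O=C1C=C[C@@](C)(CC(C)(OC)OO)O1 | intermediate
13 | (4aR,7aR)-3-methoxy-3,4a-dimethyltetrahydrofuro[3,2-c][1,2]dioxin-6(3H)-one (cis-fused 6-methoxy-4,6-dimethyl-1,2-dioxane γ-lactone; both C6 epimers) | COC1(C)C[C@@]2(C)OC(=O)C[C@H]2OO1 | intermediate
14 | allyltrimethylsilane | C=CC[Si](C)(C)C | starting material
15 | ring peroxycarbenium ion at C6 of the cis-fused dioxane lactone (not isolated) | CC=1C[C@@]2(C)OC(=O)C[C@H]2O[O+]=1 | intermediate
16 | (3S,4aR,7aR)-3-allyl-3,4a-dimethyltetrahydrofuro[3,2-c][1,2]dioxin-6(3H)-one (cis-fused 6-allyl-4,6-dimethyl-1,2-dioxane γ-lactone) | C[C@]1(CC=C)C[C@@]2(C)OC(=O)C[C@H]2OO1 | intermediate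
17 | 11-bromoundec-1-ene | C=CCCCCCCCCCBr | starting material
18 | phenylmagnesium bromide | Br[Mg]c1ccccc1 | starting material
19 | 11-phenylundec-1-ene | C=CCCCCCCCCCc1ccccc1 | intermediate
20 | 8,9-didehydroplakortolide K (E drawn; E/Z mixture) | C[C@]1(C/C=C/CCCCCCCCCc2ccccc2)C[C@@]2(C)OC(=O)C[C@H]2OO1 | intermediate
21 | plakortolide K; (3S,4aR,7aR)-3,4a-dimethyl-3-(12-phenyldodecyl)tetrahydrofuro[3,2-c][1,2]dioxin-6(3H)-one | C[C@]1(CCCCCCCCCCCCc2ccccc2)C[C@@]2(C)OC(=O)C[C@H]2OO1 | target

**Step count**

Total steps: 11. Longest linear sequence: 10 steps (steps 1 to 8, 10 and 11, from methyl pyruvate); step 9 is a one-step side branch.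

**Steps most likely to fail**

1. Step 8. What may go wrong: low facial selectivity in the capture of the peroxycarbenium ion, or heterolysis of the O–O bond and proton loss from the cation under the Lewis acid before the silane reacts. The fallback makes C6 by C–O bond formation at a tertiary radical instead of C–C bond formation at a cation; it sets out from butenolide 9 and bromide 17 and comes back to the route at target 21. Li2CuCl4-catalysed coupling of 17 with 2-phenylethylmagnesium chloride (PhCH2CH2MgCl) in THF should give 13-phenyltridec-1-ene F1. Cross metathesis of the 1,1-disubstituted alkene of 9 with F1 (second-generation Hoveyda–Grubbs catalyst (H2IMes)Cl2Ru(=CH-C6H4-2-O-i-Pr), CH2Cl2, 40 °C) should give the trisubstituted alkene (R)-5-methyl-5-(2-methyl-14-phenyltetradec-2-en-1-yl)furan-2(5H)-one F2, whose geometry does not matter. Mukaiyama–Isayama hydroperoxysilylation (Co(thd)2 with thd = 2,2,6,6-tetramethylheptane-3,5-dionate, a divalent cobalt complex, O2, Et3SiH, ClCH2CH2Cl, rt) should transfer a hydrogen atom to the electron-rich alkene in preference to the butenolide and trap the tertiary C6 radical with O2, giving (5R)-5-methyl-5-[2-methyl-14-phenyl-2-(triethylsilylperoxy)tetradecyl]furan-2(5H)-one F3 as both C6 epimers. HF·pyridine should free (5R)-5-(2-hydroperoxy-2-methyl-14-phenyltetradecyl)-5-methylfuran-2(5H)-one F4, and Et2NH in CF3CH2OH should close the dioxane as in step 7 to give 21 together with its C6 epimer, to be separated by chromatography. This path is not selective at C6 but needs neither step 10 nor step 11.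

2. Step 7. What may go wrong: amine-induced breakdown of the hydroperoxy ketal (loss of methanol or hydrogen peroxide, aza-Michael addition of the amine) outrunning a slow closure onto the hindered β-carbon next to the quaternary C4. The fallback closes the dioxane before the lactone, onto a more flexible acyclic acceptor; it sets out from Z-enoate 7 and comes back at peroxyketal 13. Ozonolysis of 7 under the conditions of step 6 should pass through the primary ozonide F5 and the carbonyl oxide F6 to methyl (2Z,4R)-6-hydroperoxy-6-methoxy-4-methyl-4-(triethylsilyloxy)hept-2-enoate F7. Et2NH in CF3CH2OH should then give methyl 2-[(3R,4R)-6-methoxy-4,6-dimethyl-4-(triethylsilyloxy)-1,2-dioxan-3-yl]acetate F8 by 6-exo-trig peroxy-Michael addition. HF·pyridine should remove the silyl group to give methyl 2-[(3R,4R)-4-hydroxy-6-methoxy-4,6-dimethyl-1,2-dioxan-3-yl]acetate F9, which should lactonise to 13 with a trace of pyridinium p-toluenesulfonate. Only the C3 epimer with the acetate arm cis to the C4 oxygen can lactonise; the other is expected to be recycled by renewed amine treatment through retro-Michael and Michael addition.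

3. Step 6. What may go wrong: competing ozone attack on the butenolide alkene, and cleavage of the primary ozonide in the unwanted sense, lowering the amount of a hydroperoxy ketal that tolerates little purification. The fallback makes the hydroperoxy ketal by acid-catalysed perhydrolysis of a ketal instead of by trapping a carbonyl oxide; it sets out from butenolide 9 and comes back at hydroperoxy ketal 12. Lemieux–Johnson cleavage (OsO4 cat., NaIO4, 2,6-lutidine, dioxane/H2O) should pass through (5R)-5-(2,3-dihydroxy-2-methylpropyl)-5-methylfuran-2(5H)-one F10 to (R)-5-methyl-5-(2-oxopropyl)furan-2(5H)-one F11. HC(OMe)3 in MeOH with a trace of pyridinium p-toluenesulfonate should give (R)-5-(2,2-dimethoxypropyl)-5-methylfuran-2(5H)-one F12. Exchange of one methoxy group with anhydrous H2O2 in Et2O and a trace of camphorsulfonic acid should then give 12.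

**Further compounds**

F1 | step 8 | 13-phenyltridec-1-ene | C=CCCCCCCCCCCCc1ccccc1
F2 | step 8 | (R)-5-methyl-5-(2-methyl-14-phenyltetradec-2-en-1-yl)furan-2(5H)-one | O=C1C=C[C@@](C)(CC(C)=CCCCCCCCCCCCc2ccccc2)O1
F3 | step 8 | (5R)-5-methyl-5-[2-methyl-14-phenyl-2-(triethylsilylperoxy)tetradecyl]furan-2(5H)-one | O=C1C=C[C@@](C)(CC(C)(OO[Si](CC)(CC)CC)CCCCCCCCCCCCc2ccccc2)O1
F4 | step 8 | (5R)-5-(2-hydroperoxy-2-methyl-14-phenyltetradecyl)-5-methylfuran-2(5H)-one | O=C1C=C[C@@](C)(CC(C)(OO)CCCCCCCCCCCCc2ccccc2)O1
F5 | step 7 | primary ozonide of Z-enoate 7 | COC(=O)/C=C\[C@](C)(O[Si](CC)(CC)CC)CC1(C)COOO1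
F6 | step 7 | carbonyl oxide from Z-enoate 7 | COC(=O)/C=C\[C@](C)(O[Si](CC)(CC)CC)CC(C)=[O+][O-]
F7 | step 7 | methyl (2Z,4R)-6-hydroperoxy-6-methoxy-4-methyl-4-(triethylsilyloxy)hept-2-enoate | COC(=O)/C=C\[C@](C)(O[Si](CC)(CC)CC)CC(C)(OC)OO
F8 | step 7 | methyl 2-[(3R,4R)-6-methoxy-4,6-dimethyl-4-(triethylsilyloxy)-1,2-dioxan-3-yl]acetate | COC1(C)C[C@@](C)(O[Si](CC)(CC)CC)[C@@H](CC(=O)OC)OO1
F9 | step 7 | methyl 2-[(3R,4R)-4-hydroxy-6-methoxy-4,6-dimethyl-1,2-dioxan-3-yl]acetate | COC1(C)C[C@@](C)(O)[C@@H](CC(=O)OC)OO1
F10 | step 6 | (5R)-5-(2,3-dihydroxy-2-methylpropyl)-5-methylfuran-2(5H)-one | O=C1C=C[C@@](C)(CC(C)(O)CO)O1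
F11 | step 6 | (R)-5-methyl-5-(2-oxopropyl)furan-2(5H)-one | O=C1C=C[C@@](C)(CC(C)=O)O1
F12 | step 6 | (R)-5-(2,2-dimethoxypropyl)-5-methylfuran-2(5H)-one | O=C1C=C[C@@](C)(CC(C)(OC)OC)O1
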